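The ring is numbered C1 (CHOBz beside the quaternary carbon), C2=C3, C4 (CHOBz), C5 (CHOH), C6 (quaternary carbinol), with C7 the CH2OH carbon. Everything rests on the hidden mirror plane through C6 and C3 of the six-membered ring: the target is traced back to the achiral dienol 9, 1-(silyloxymethyl)cyclohexa-2,5-dien-1-ol. A chiral bis-hydroxamic acid–hafnium catalyst, anchored on the C6 hydroxyl, epoxidizes only the C4=C5 alkene on the hydroxyl face, closing the oxirane and fixing C4, C5 and C6 in one operation. Benzoate then opens the oxirane at C4 with inversion, and the untouched C1=C2 alkene is later transposed into the C1 benzoate and the C2=C3 alkene.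

Key step: step 6

Convention: α is the ring face that carries the C6 hydroxyl, β the face that carries the C6 CH2O arm; locants C1–C7 are those of the first paragraph.

Assumption: the sense of induction of the bis-hydroxamic acid ligand on this cyclic dienol cannot be read from open-chain cases, so the ligand antipode that leads to 10 is to be identified in a pilot run; both antipodes derive from the two enantiomers of trans-cyclohexane-1,2-diamine.

Step 1
Reactants: 1 benzoic acid
Product: 2 cyclohexa-2,5-diene-1-carboxylic acid
Conditions: Na, NH3(l), EtOH, −78 to −33 °C; NH4Cl; aq. HCl to pH 2, 0 °C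
Reagents that add atoms: none
Why: Birch reduction: the carboxylate directs the two protonations to the ipso and para carbons, so the unconjugated 2,5-diene acid should result and no stereocenter is formed.

Step 2
Reactants: 2 cyclohexa-2,5-diene-1-carboxylic acid, 3 iodomethane
Product: 4 methyl cyclohexa-2,5-diene-1-carboxylate
Conditions: MeI, KHCO3, DMF, rt
Reagents that add atoms: iodomethane, CI
Why: Carboxylate O-alkylation (SN2 on iodomethane) under bicarbonate, a base too weak to remove the doubly allylic C–H and pull the skipped diene into conjugation.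

Step 3
Reactants: 4 methyl cyclohexa-2,5-diene-1-carboxylate
Product: 6 methyl 1-hydroxycyclohexa-2,5-diene-1-carboxylate, via potassium ester enolate 5 (not isolated)
Conditions: KN(SiMe3)2, THF, −78 °C; then 2-(benzenesulfonyl)-3-phenyloxaziridine, −78 °C; aq. NH4Cl at −78 °C
Reagents that add atoms: 2-(benzenesulfonyl)-3-phenyloxaziridine, O=S(=O)(N1OC1c1ccccc1)c1ccccc1
Why: Davis oxidation of an ester enolate: the cross-conjugated dienolate should take the electrophilic oxaziridine oxygen at its α-carbon, the site at which such enolates are alkylated in Birch reductive alkylations, so both alkenes stay unconjugated and the product is achiral.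

Step 4
Reactants: 6 methyl 1-hydroxycyclohexa-2,5-diene-1-carboxylate
Product: 7 1-(hydroxymethyl)cyclohexa-2,5-dien-1-ol
Conditions: LiAlH4, Et2O, 0 °C; H2O, 15% aq. NaOH, H2O
Reagents that add atoms: none
Why: LiAlH4 reduction of the ester to the primary alcohol, worked up under base because the doubly allylic tertiary carbinol would dehydrate and aromatize in acid, while the isolated alkenes are inert to hydride.

Step 5
Reactants: 7 1-(hydroxymethyl)cyclohexa-2,5-dien-1-ol, 8 tert-butyl(chloro)dimethylsilane
Product: 9 1-{[tert-butyl(dimethyl)silyl]oxymethyl}cyclohexa-2,5-dien-1-ol (achiral, mirror plane through C6 and C3)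
Conditions: TBSCl (1.05 equiv), imidazole, CH2Cl2, 0 °C
Reagents that add atoms: tert-butyl(chloro)dimethylsilane, CC(C)(C)[Si](C)(C)Cl
Why: Chemoselective silylation: the chlorosilane/imidazole pair reacts with the primary hydroxyl much faster than with the tertiary one, which leaves the C6 hydroxyl as the only free directing group and puts a bulky, non-coordinating arm on C7.

Step 6
Reactants: 9 1-{[tert-butyl(dimethyl)silyl]oxymethyl}cyclohexa-2,5-dien-1-ol
Product: 10 (1S,2S,6S)-2-{[tert-butyl(dimethyl)silyl]oxymethyl}-7-oxabicyclo[4.1.0]hept-3-en-2-ol (C4–C5 α-oxirane cis to the 6α-hydroxyl; C1=C2 alkene and C3 methylene unchanged)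
Conditions: Hf(OtBu)4 (10 mol %), chiral C2-symmetric bis-hydroxamic acid ligand [N,N'-dihydroxy-N,N'-bis(diarylacetyl)-trans-cyclohexane-1,2-diamine, 12 mol %], PhC(CH3)2OOH (1.3 equiv), MgO, 4 Å molecular sieves, toluene, 0 °C
Reagents that add atoms: cumene hydroperoxide, CC(C)(OO)c1ccccc1
Why: The tertiary C6–OH exchanges onto the tetravalent hafnium centre held by the bis-hydroxamate, the cumyl peroxide binds to the same metal, and its electrophilic oxygen is passed within the complex to one of the two flanking alkenes. The closest known reaction type is the bis-hydroxamic acid–metal-catalysed, hydroxyl-directed asymmetric epoxidation of tertiary allylic alcohols together with the enantiotopic-alkene-selective epoxidation of divinyl carbinols, of which this ring-locked dienol is a new member. The oxirane closes by concerted syn addition of the peroxide oxygen across C4=C5, so that C4–O and C5–O form on one face as a three-membered ring fused to the six-membered ring. C4 and C5 are fixed by the metal–alkoxide tether, which reaches only the face of the C6 hydroxyl and so gives the cis epoxy alcohol, and C6 becomes stereogenic through the ligand's choice between the enantiotopic C4=C5 and C1=C2 alkenes. The step needs enantiotopic-alkene selection, syn-face selection and mono-epoxidation, which the ligand pocket, the single free hydroxyl (C7 is silylated and its bulky arm holds the C6–OH over the ring) and the limited oxidant charge should secure, while MgO keeps the acid-labile dienol from aromatizing. Any mono-epoxide of the wrong enantiomeric series still presents the alkene the catalyst prefers and should be consumed faster to the achiral bis-epoxide, which should raise the enantiopurity of 10.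

Step 7
Reactants: 10 syn-4α,5α-epoxy alcohol, 1 benzoic acid
Product: 11 4β-benzoyloxy-6β-{[tert-butyl(dimethyl)silyl]oxymethyl}cyclohex-1-ene-5α,6α-diol (C1=C2 alkene, C3 methylene)
Conditions: PhCO2H (1.5 equiv), Ti(OiPr)4 (1.5 equiv), CH2Cl2, 0 °C to rt; aq. KNaC4H4O6
Reagents that add atoms: benzoic acid, OC(=O)c1ccccc1
Why: Titanium-assisted opening of a 2,3-epoxy alcohol: the tetravalent titanium alkoxide of C6–OH activates the oxirane and benzoate attacks C4 (C-3 of the epoxy alcohol, whereas C5 is neopentyl) by SN2 from the β face, so inversion at C4 should give the trans C4-benzoate/C5-hydroxyl pair while C5 and C6 are untouched.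

Step 8
Reactants: 11 4β-benzoate 5α,6α-diol, 12 2-methoxypropene
Product: 13 5α,6α-O-isopropylidene acetal of 11 (cis-fused dioxolane; 4β-benzoate, C7 TBS ether, C1=C2 alkene)
Conditions: 2-methoxypropene, PPTS (cat.), CH2Cl2, 0 °C
Reagents that add atoms: 2-methoxypropene, COC(C)=C
Why: Acid-catalysed acetalization closes a cis-fused dioxolane over the cis C5/C6 diol, which masks both α-hydroxyls so that neither can direct or be acylated later, and no stereocenter is touched.

Step 9
Reactants: 13 acetonide TBS ether
Product: 14 primary alcohol (C7–OH free; 4β-benzoate, 5α,6α-acetonide, C1=C2 alkene)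
Conditions: HF·pyridine, pyridine, THF, 0 °C to rt
Reagents that add atoms: none
Why: Fluoride-driven desilylation of the primary silyl ether under buffered, non-basic conditions, so that no alkoxide is present to shift the benzoate and the acetonide is retained.

Step 10
Reactants: 14 homoallylic alcohol
Product: 15 1β,2β-epoxide (oxirane cis to the C7 arm; 4β-benzoate, 5α,6α-acetonide, C7–OH)
Conditions: VO(acac)2 (5 mol %), tBuOOH (1.5 equiv, decane), CH2Cl2, 0 °C to rt
Reagents that add atoms: tert-butyl hydroperoxide, CC(C)(C)OO
Why: Vanadium-catalysed hydroxyl-directed epoxidation of a homoallylic alcohol: the vanadate ester of the β-placed C7–OH, the only free hydroxyl, passes the peroxide oxygen to the β face of C1=C2, which sets C1 trans to the C6 oxygen.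

Step 11
Reactants: 15 1β,2β-epoxide
Product: 18 4β-benzoyloxy-5α,6α-O-isopropylidene-cyclohex-2-ene-1β-ol carrying the free C7 hydroxymethyl group (C2=C3 alkene), via hydroxy selenide 16 (not isolated), via selenoxide 17 (not isolated)
Conditions: (PhSe)2, NaBH4, EtOH, 0 °C to rt; then THF, 30% aq. H2O2, pyridine, 0 °C to rt
Reagents that add atoms: none
Why: Epoxide-to-allylic-alcohol transposition by selenide opening and selenoxide syn-elimination: benzeneselenolate opens the oxirane trans-diaxially at C2 (C1 is neopentyl), which keeps the C1–O bond and its β configuration, and the selenoxide then eliminates towards the C3 hydrogen, away from the carbinol carbon, to give the C2=C3 alkene.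

Step 12
Reactants: 18 allylic diol, 19 chlorotriethylsilane, 20 benzoyl chloride
Product: 22 1β,4β-bis(benzoyloxy)-5α,6α-O-isopropylidene-cyclohex-2-ene with the C7 triethylsilyl ether, via triethylsilyl ether 21 (not isolated)
Conditions: Et3SiCl (1.05 equiv), pyridine, CH2Cl2, −40 to 0 °C; then BzCl (2 equiv), DMAP, rt
Reagents that add atoms: chlorotriethylsilane, CC[Si](Cl)(CC)CC; benzoyl chloride, O=C(Cl)c1ccccc1
Why: Selective silylation followed by DMAP-catalysed acylation: the primary C7–OH is silylated first on steric grounds, and the remaining secondary C1–OH is then benzoylated with retention because its C–O bond is not broken.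

Step 13
Reactants: 22 bis-benzoate acetonide silyl ether
Product: 23 (1S,4R,5S,6S)-1,4-bis(benzoyloxy)-6-(hydroxymethyl)cyclohex-2-ene-5,6-diol in the numbering used here (1β- and 4β-benzoates, 5α- and 6α-hydroxyls), the target
Conditions: CF3CO2H/H2O (4:1), CH2Cl2, 0 °C
Reagents that add atoms: none
Why: Acid hydrolysis removes the isopropylidene acetal and the triethylsilyl ether in one operation without breaking any ring C–O bond, and the short, cold exposure is chosen to keep the benzoates from migrating to the freed hydroxyls.

Compound list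
1 | benzoic acid | OC(=O)c1ccccc1 | starting material
2 | cyclohexa-2,5-diene-1-carboxylic acid | OC(=O)C1C=CCC=C1 | intermediate
3 | iodomethane | CI | starting material
4 | methyl cyclohexa-2,5-diene-1-carboxylate | COC(=O)C1C=CCC=C1 | intermediate
5 | potassium enolate of 4 | COC([O-])=C1C=CCC=C1.[K+] | intermediate
6 | methyl 1-hydroxycyclohexa-2,5-diene-1-carboxylate | COC(=O)C1(O)C=CCC=C1 | intermediate
7 | 1-(hydroxymethyl)cyclohexa-2,5-dien-1-ol | OCC1(O)C=CCC=C1 | intermediate
8 | tert-butyl(chloro)dimethylsilane | CC(C)(C)[Si](C)(C)Cl | starting material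
9 | 1-{[tert-butyl(dimethyl)silyl]oxymethyl}cyclohexa-2,5-dien-1-ol | OC1(CO[Si](C)(C)C(C)(C)C)C=CCC=C1 | intermediate
10 | (1S,2S,6S)-2-{[tert-butyl(dimethyl)silyl]oxymethyl}-7-oxabicyclo[4.1.0]hept-3-en-2-ol (4α,5α-epoxide, 6α-OH) | C1=CC[C@@H]2O[C@@H]2[C@@]1(O)CO[Si](C)(C)C(C)(C)C | intermediate
11 | 4β-benzoyloxy-6β-{[tert-butyl(dimethyl)silyl]oxymethyl}cyclohex-1-ene-5α,6α-diol | C1=CC[C@@H](OC(=O)c2ccccc2)[C@H](O)[C@@]1(O)CO[Si](C)(C)C(C)(C)C | intermediate
12 | 2-methoxypropene | COC(C)=C | starting material
13 | 5α,6α-O-isopropylidene acetal of 11 | C1=CC[C@@H](OC(=O)c2ccccc2)[C@@H]2OC(C)(C)O[C@]12CO[Si](C)(C)C(C)(C)C | intermediate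
14 | 4β-benzoyloxy-5α,6α-O-isopropylidene-cyclohex-1-ene with free C7 hydroxymethyl | C1=CC[C@@H](OC(=O)c2ccccc2)[C@@H]2OC(C)(C)O[C@]12CO | intermediate
15 | 1β,2β-epoxide of 14 | [C@H]12O[C@H]1C[C@@H](OC(=O)c4ccccc4)[C@@H]3OC(C)(C)O[C@]23CO | intermediate
16 | 1β-hydroxy-2α-(phenylselanyl) 4β-benzoate 5α,6α-acetonide (hydroxy selenide) | O[C@H]1[C@H]([Se]c2ccccc2)C[C@@H](OC(=O)c2ccccc2)[C@@H]2OC(C)(C)O[C@]12CO | intermediate
17 | selenoxide of 16 (both configurations at selenium) | O[C@H]1[C@H]([Se](=O)c2ccccc2)C[C@@H](OC(=O)c2ccccc2)[C@@H]2OC(C)(C)O[C@]12CO | intermediate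
18 | 4β-benzoyloxy-5α,6α-O-isopropylidene-cyclohex-2-en-1β-ol with free C7 hydroxymethyl | O[C@H]1C=C[C@@H](OC(=O)c2ccccc2)[C@@H]2OC(C)(C)O[C@]12CO | intermediate
19 | chlorotriethylsilane | CC[Si](Cl)(CC)CC | starting material
20 | benzoyl chloride | O=C(Cl)c1ccccc1 | starting material
21 | C7 triethylsilyl ether of 18 | O[C@H]1C=C[C@@H](OC(=O)c2ccccc2)[C@@H]2OC(C)(C)O[C@]12CO[Si](CC)(CC)CC | intermediate
22 | 1β,4β-bis(benzoyloxy)-5α,6α-O-isopropylidene-cyclohex-2-ene, C7 triethylsilyl ether | O=C(O[C@H]1C=C[C@@H](OC(=O)c2ccccc2)[C@@H]2OC(C)(C)O[C@]12CO[Si](CC)(CC)CC)c1ccccc1 | intermediate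
23 | (1S,4R,5S,6S)-1,4-bis(benzoyloxy)-6-(hydroxymethyl)cyclohex-2-ene-5,6-diol (CNP0212417.1) | O=C(O[C@H]1C=C[C@@H](OC(=O)c2ccccc2)[C@H](O)[C@@]1(O)CO)c1ccccc1 | target

Total step count: 13. Longest linear sequence: 13 steps (1 to 23).

Steps most likely to fail

Step 6. What may go wrong: weak discrimination between the two enantiotopic alkenes on a flat, ring-locked dienol, or metal-induced dehydration and aromatization of the dienol before oxygen transfer. The fallback sets out from 9 and comes back at 11. The dienol is epoxidized without a chiral ligand (VO(acac)2, tBuOOH, 2,6-lutidine, toluene, 0 °C). Hydroxyl direction should again give only the syn epoxy alcohol, now as 10 together with its mirror image, the enantiomeric syn-epoxy alcohol F1. The mixture is opened with PhCO2H/Ti(OiPr)4 as in step 7 to 11 together with the enantiomeric hydroxy benzoate F2. The two are separated by preparative chromatography on a chiral stationary phase, the benzoate serving as chromophore, which returns single-enantiomer 11 at the cost of half the material.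

Step 7. What may go wrong: competing benzoate attack at C5, acid-promoted ionization of the allylic tertiary carbinol, or shift of the new benzoate to the neighbouring hydroxyl on the titanium centre. The fallback sets out from 10 and comes back at 11. The oxirane is opened without Lewis acid by hydroxide (aq. KOH, DMSO, 60 °C), which by SN2 attack at the unhindered C4 should give the 4β,5α,6α-triol F3. Its C4 hydroxyl, the only unhindered secondary one, is then benzoylated selectively (BzCl, 1 equiv, pyridine, CH2Cl2, −40 °C) to reach 11.

Step 11. What may go wrong: loss of the C4 benzoate by ethanolysis or hydride attack in the basic selenolate medium, or over-oxidation of the new alkene by selenium peracids. The fallback sets out from 15 and comes back at 22; because both C1 and C4 end as benzoates, the ester need not be carried through this step. The benzoate is removed on purpose (K2CO3, MeOH, 0 °C) to give the epoxy diol F4. Selenolate opening as in step 11 gives the hydroxy selenide F5, and H2O2 converts it through the selenoxide F6 into the allylic triol F7. Et3SiCl/pyridine at −40 °C silylates the primary hydroxyl to the silyl ether diol F8, and excess BzCl/DMAP benzoylates both secondary allylic hydroxyls to give 22.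

Further compounds
F1 | step 6 | (1R,2R,6R)-2-{[tert-butyl(dimethyl)silyl]oxymethyl}-7-oxabicyclo[4.1.0]hept-3-en-2-ol (enantiomer of 10) | C1=CC[C@H]2O[C@H]2[C@]1(O)CO[Si](C)(C)C(C)(C)C
F2 | step 6 | enantiomer of 11 | C1=CC[C@H](OC(=O)c2ccccc2)[C@@H](O)[C@]1(O)CO[Si](C)(C)C(C)(C)C
F3 | step 7 | 6β-{[tert-butyl(dimethyl)silyl]oxymethyl}cyclohex-1-ene-4β,5α,6α-triol | C1=CC[C@@H](O)[C@H](O)[C@@]1(O)CO[Si](C)(C)C(C)(C)C
F4 | step 11 | 1β,2β-epoxy-5α,6α-O-isopropylidene-cyclohexan-4β-ol with free C7 hydroxymethyl | [C@H]12O[C@H]1C[C@@H](O)[C@@H]3OC(C)(C)O[C@]23CO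
F5 | step 11 | 2α-(phenylselanyl)-5α,6α-O-isopropylidene-cyclohexane-1β,4β-diol with free C7 hydroxymethyl | O[C@H]1[C@H]([Se]c2ccccc2)C[C@@H](O)[C@@H]2OC(C)(C)O[C@]12CO
F6 | step 11 | selenoxide of F5 | O[C@H]1[C@H]([Se](=O)c2ccccc2)C[C@@H](O)[C@@H]2OC(C)(C)O[C@]12CO
F7 | step 11 | 5α,6α-O-isopropylidene-cyclohex-2-ene-1β,4β-diol with free C7 hydroxymethyl | O[C@H]1C=C[C@@H](O)[C@@H]2OC(C)(C)O[C@]12CO
F8 | step 11 | C7 triethylsilyl ether of F7 | O[C@H]1C=C[C@@H](O)[C@@H]2OC(C)(C)O[C@]12CO[Si](CC)(CC)CC
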